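(The earlier runs and the new flask are simulated on assumed constants.)

In a one-step world the catalyst stays as charged, substrate falls pseudo-first-order, and a larger charge simply shortens the clock. The first chemist therefore expects the rate at fixed conversion to follow the charge, giving 2.00 for dbl and 0.200 for ratio. Her evidence is the first reading, where the winter run has made 2.02 times the midnight run's amount of product on 2.00 times its catalyst.

| setting | midnight | winter | flask |
|---|---|---|---|
| substrate | 2.1 M | 1.5 M | 1.5 M |
| free catalyst | 1.5 mM | 3 mM | 1.5 mM |
| remark | run made earlier | run made earlier |  |

| run | time / min | product / % | substrate / % |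
|---|---|---|---|
| midnight | 0.417 | 2.3 | 96.3 |
| midnight | 0.667 | 4.1 | 96.5 |
| midnight | 1.00 | 8.6 | 94.5 |
| midnight | 2.00 | 11.2 | 86.6 |
| midnight | 3.00 | 17.6 | 83.0 |
| midnight | 5.00 | 24.6 | 75.4 |
| winter | 0.417 | 6.5 | 93.0 |
| winter | 1.33 | 21.0 | 78.5 |
| winter | 2.00 | 28.5 | 73.3 |
| winter | 3.00 | 37.4 | 62.2 |
| winter | 5.00 | 49.8 | 50.8 |

(each reading ± 1 percentage point)

- factor on the rate of making product when 30 % of the substrate are converted if free catalyst is charged twice over
- factor on the rate when 30 % of the substrate are converted if free catalyst is charged at 0.30 mM instead

- what was read earlier has a scatter of 1 percentage point, one standard deviation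
- what may be going on: substrate + free catalyst <-> catalyst intermediate A; catalyst intermediate A -> catalyst intermediate B; catalyst intermediate B -> free catalyst + product; free catalyst <-> dormant form

The second chemist, who made the forecast, disagrees: “The loss therefore follows clock time, not conversion.” She gives dbl 2.7 (2.2 to 3.3) and ratio 0.12 (0.06 to 0.19).

My own reckoning starts from the winter run, which is the doubled flask. Its substrate decays at 0.174 min⁻¹ at first, but at 0.101 min⁻¹ late on. As a reading, with its scatter, activity in the winter run is lost at 0.143 min⁻¹.

Dividing that loss rate by the starting conversion rate removes time. In the winter run this gives 0.821. If the loss keeps the clock, the flask's value grows with its smaller charge to 1.64, the loss per conversion. Activity left is then one minus this quantity times ln(1/fraction of substrate left), here 0.357. The winter run keeps 0.707 and the flask 0.414, so I commit to dbl 3.41, above the forecast.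

The simulation gives dbl 3.27, more than the forecast's 2.7, and ratio 0.124, within the forecast's range; the one-step view had 2.00 and 0.200. The one-step view keeps the start: in the flask at 0.600 min, the dormant form holds 11.1 % of the catalyst charged.

    substrate + free catalyst ⇌ catalyst intermediate A (K = 1.80 M⁻¹, k = 3.48 M⁻¹ s⁻¹)
    catalyst intermediate A → catalyst intermediate B (k = 3.10 s⁻¹)
    catalyst intermediate B → free catalyst + product (k = 62.9 s⁻¹)
    free catalyst ⇌ dormant form (K = 5.40, k = 0.00685 s⁻¹)

At 0.30 mM, the loss per conversion scaled from 1.64 reaches 2.93 when multiplied by 0.357, which is past 1, so for that flask the straight line of loss no longer holds at 30 %. The rate per catalyst charged in that flask is 0.621 of the flask's, or, on my estimate of 0.414 for the flask, 0.257 of starting activity. In the flask at 6.00 min, free catalyst has a forward half-life of 0.19 s towards catalyst intermediate A, far shorter than the 1.7 min towards the dormant form. Yet the dormant form then holds 61.9 % of the catalyst charged, and catalyst intermediate A 15.6 %.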